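(The readings are simulated with made-up constants; scatter was added.)

A flask cannot make product beyond what its partner pays for, if each product costs one partner and each protic impurity destroys one. That pairing is our assumption, since the earlier runs reach no more than 10.5% product.

| setting | larch | oak | birch | north-west | south-east | south-west | north |
|---|---|---|---|---|---|---|---|
| substrate | 0.050 M | 0.050 M | 0.050 M | 0.050 M | 0.050 M | 0.050 M | 0.050 M |
| partner | 1.3 equiv | 1.3 equiv | 2 equiv | 1.30 equiv | 1.30 equiv | 1.30 equiv | 1.30 equiv |
| protic impurity | 0.017 M | 0.038 M | 0.025 M | 0.0250 M | 0.0250 M | 0.0250 M | 0.0250 M |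
| free catalyst | 2 mol% | 2 mol% | 2 mol% | 2 mol% | 2 mol% | 2 mol% | 2 mol% |
| temperature | −20 °C | 22 °C | −20 °C | 10 °C | 60 °C | −15 °C | 35 °C |
| remark | run made earlier | run made earlier | run made earlier |  |  |  |  |
| time |  |  |  | 8.0 h | 8.0 h | 8.0 h | 8.0 h |

* the flask with the highest amount of product, in percent of the substrate charged ("all alike" if they lie within 1.5 percentage points) (north-west / south-east / south-west / north / all alike)
* final product, as a percentage of the substrate charged, in north-west
* final product, as a percentage of the substrate charged, in south-east
* final product, as a percentage of the substrate charged, in south-west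
* final product, as a percentage of the substrate charged, in north

- larch (time / h: product / %, substrate / %): 4.00: 0, 98.3; 6.00: 0.6, 99.1; 12.0: 0.5, 98.5; 20.0: 0.3, 98.3; 40.0: 0.1, 97.4
- oak (time / h: product / %, substrate / %): 1.00: 2.1, 97.4; 2.00: 2.2, 95.1; 3.00: 4.3, 93.0; 4.00: 5.4, 91.5; 6.00: 10.5, 89.1
- birch (time / h: product / %, substrate / %): 8.00: 0.3, 97.5; 20.0: 0.4, 97.4; 25.0: 0.2, 98.3; 40.0: 0.5, 98.2

(each reading ± 0.5 percentage points)

We read the tables column against column. In oak, product and substrate sum to 96.9% after 4.00 h but 99.6% after 6.00 h, and the mean of all its sums is 98.1%. So, with a scatter of 0.5 percentage points on each reading, about 1.9 points of the substrate stands in neither column, which is of the size of the 2 mol% catalyst loading. Larch, at −20 °C, shows 0.1% product after 40.0 h, far less than oak although it ran longer. Birch, also cold but with 2 equiv of partner, shows 0.5% after 40.0 h. Cold, then, larch and birch are both slow. Speed tells us how fast a flask moves, but not where it stops.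

For that we define the partner budget b, the partner charged less the protic impurity charged, per substrate charged. In the asked flasks 1.30 equiv less 0.500 leaves b = 80.0% of the substrate. So partner, not substrate, is the limiting reagent. South-east is the hottest flask, and if it spends its partner within 8.0 h, we expect it to end near b.

The forecast names south-east as the richest flask, with 90% there (range 50% to 100%), 40% in north, 4% in north-west and 0.1% in south-west: “Over 8 h that is about 4%, 40% and near completion.” Our figure for south-east is lower than the forecast's.

The flasks give 2.21% in north-west, 80.9% in south-east, 0.0236% in south-west and 56.6% in north, so south-east holds the most.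

    2 catalyst intermediate B ⇌ resting dimer, settled at all times (K = 525 M⁻¹, ΔH = −25.0 kJ mol⁻¹)
    substrate + catalyst intermediate A → catalyst intermediate B (k = 0.180 M⁻¹ s⁻¹, Ea = 55.0 kJ mol⁻¹)
    partner + free catalyst → catalyst intermediate A (k = 0.155 M⁻¹ s⁻¹, Ea = 38.0 kJ mol⁻¹)
    catalyst intermediate B → free catalyst + product (k = 0.00241 s⁻¹, Ea = 96.0 kJ mol⁻¹)
    partner + protic impurity → quenched reagent (k = 0.00385 M⁻¹ s⁻¹, Ea = 67.0 kJ mol⁻¹)
    (constants at 35 °C)

South-east ends 0.90 points above b, with partner at 0% and 1.9% of the protic impurity unspent, which is worth 0.95 points of substrate. After 80.0 h it still reads 80.9%. The neighbouring flask is south-east with 0.780 equiv of partner, so its b is 28.0%. Its unspent impurity, 21.1% of the charge, adds 11 points, which makes 38.6%. That flask ends with partner at 0% and product at 38.6%.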